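**Retrosynthetic overview**
1. The last C–C bond is a Heck coupling between a ring-bound vinyl carbinol and the (2E,4E)-5-bromopentadienamide of 2-amino-3-hydroxycyclopentenone (acid part from glutaconaldehyde enolate).
2. The ring C2–N bond comes from copper-catalysed amidation of a 2-iodocyclohexenone with (2E,4E,6R)-4,6-dimethyldeca-2,4-dienamide.
3. Key step for that amide: a Johnson–Claisen [3,3]-sigmatropic rearrangement of an isopropenyl carbinol forges C2–C3 and fixes the 4E trisubstituted olefin next to the 6R centre, which is bought in (S)-3-bromo-2-methylpropan-1-ol.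
4. The iodoenone comes from (−)-quinic acid: its carbinol centres supply C5, and vinyl addition to the C4 ketone, cis-acetonide formation and loss of the trans oxygen fix C4.
5. Ring order: no carbocycle is built. Ring A (cyclohexenone) is the quinic acid ring, ring B (cyclopentenone) is bought, and only a temporary dioxolane is closed and later reopened.

Assumption: (S)-3-bromo-2-methylpropan-1-ol, glutaconaldehyde potassium salt and 2-amino-3-hydroxycyclopent-2-en-1-one hydrochloride are bought as catalogue compounds.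

**Route**

Step 1
Reactants: 1 (−)-quinic acid
Product: 2 methyl quinate
Conditions: MeOH, Amberlyst 15, reflux
Reagents that add atoms: methanol (CO)
Why: Fischer esterification masks C1 as the α-hydroxy ester and touches no stereocentre.

Step 2
Reactants: 2 methyl quinate
Product: 3 methyl 3,5-bis-O-(tert-butyldimethylsilyl)quinate
Conditions: TBSCl (2.2 equiv), imidazole, DMF, 0 °C to rt
Reagents that add atoms: tert-butyldimethylsilyl chloride (CC(C)(C)[Si](C)(C)Cl)
Why: Regioselective silylation takes the two flanking secondary hydroxyls, leaving the hindered 4-OH and the tertiary 1-OH free.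

Step 3
Reactants: 3 methyl 3,5-bis-O-(tert-butyldimethylsilyl)quinate
Product: 4 methyl (3R,5R)-3,5-bis[(tert-butyldimethylsilyl)oxy]-1-hydroxy-4-oxocyclohexane-1-carboxylate
Conditions: RuCl3 (cat.), NaIO4, EtOAc/MeCN/H2O, rt
Reagents that add atoms: none
Why: Catalytic ruthenium tetroxide oxidation converts the only secondary alcohol into the ketone; the two R-configured silyloxy carbons stay.

Step 4
Reactants: 4 methyl (3R,5R)-3,5-bis[(tert-butyldimethylsilyl)oxy]-1-hydroxy-4-oxocyclohexane-1-carboxylate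
Product: 5 methyl 3,5-bis-O-(tert-butyldimethylsilyl)-4-C-ethenylquinate (4-OH on the face of 1-OH)
Conditions: CH2=CHMgBr (3 equiv), THF, −78 to −20 °C; aq NH4Cl
Reagents that add atoms: vinylmagnesium bromide (C=C[Mg]Br)
Why: Grignard 1,2-addition (one equivalent is spent on the 1-OH) is expected anti to the axial 3-silyloxy group; the face does not matter, because the twofold symmetry of the 3R,5R-diol makes both C4 epimers give the same β-hydroxy ketone after step 7.

Step 5
Reactants: 5 methyl 3,5-bis-O-(tert-butyldimethylsilyl)-4-C-ethenylquinate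
Product: 7 methyl 4-C-ethenyl-3,4-O-isopropylidenequinate, via tetraol 6 (not isolated)
Conditions: TsOH·H2O, MeOH, 40 °C; evaporate; Me2C(OMe)2, acetone, rt
Reagents that add atoms: 2,2-dimethoxypropane (COC(C)(C)OC)
Why: Acid methanolysis removes both silyl ethers and thermodynamic acetalization takes the only cis-vicinal diol (the tertiary 4-OH and the secondary OH on its face), so the trans secondary OH is left free for later elimination and C4 is tied to a bought carbinol centre.

Step 6
Reactants: 7 methyl 4-C-ethenyl-3,4-O-isopropylidenequinate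
Product: 8 4-ethenyl-1-(hydroxymethyl)-3,4-O-isopropylidenecyclohexane-1,3,4,5-tetrol
Conditions: LiAlH4, THF, 0 °C
Reagents that add atoms: none
Why: Hydride reduction of the α-hydroxy ester gives the 1,2-diol needed for cleavage; acetonide and vinyl group are inert.

Step 7
Reactants: 8 4-ethenyl-1-(hydroxymethyl)-3,4-O-isopropylidenecyclohexane-1,3,4,5-tetrol
Product: 9 (3R,4S,5R)-4-ethenyl-5-hydroxy-3,4-(isopropylidenedioxy)cyclohexan-1-one
Conditions: NaIO4, THF/H2O, 0 °C
Reagents that add atoms: none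
Why: Malaprade glycol cleavage unveils the C1 ketone; the only other vicinal oxygens are locked in the acetonide.

Step 8
Reactants: 9 (3R,4S,5R)-4-ethenyl-5-hydroxy-3,4-(isopropylidenedioxy)cyclohexan-1-one
Product: 11 (4S,5R)-4-ethenyl-4,5-(isopropylidenedioxy)cyclohex-2-en-1-one, via mesylate 10 (not isolated)
Conditions: MsCl, Et3N, CH2Cl2, 0 °C to rt
Reagents that add atoms: none
Why: Mesylation of the lone free secondary OH and E1cB elimination give the enone, while the acetonide oxygen (a poor leaving group under Et3N) stays, which fixes the cis-4,5-diol as 4S,5R.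

Step 9
Reactants: 11 (4S,5R)-4-ethenyl-4,5-(isopropylidenedioxy)cyclohex-2-en-1-one
Product: 12 (4S,5R)-4-ethenyl-2-iodo-4,5-(isopropylidenedioxy)cyclohex-2-en-1-one
Conditions: I2, pyridine, CH2Cl2, 0 °C to rt
Reagents that add atoms: iodine ([I][I])
Why: Johnson α-iodination (pyridine conjugate addition, enolate iodination, elimination) is specific for the enone α-carbon and leaves the isolated vinyl group alone.

Step 10
Reactants: 13 (S)-3-bromo-2-methylpropan-1-ol
Product: 14 (R)-2-methylhexan-1-ol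
Conditions: n-PrMgCl (3 equiv), Li2CuCl4 (5 mol %), THF, −78 to 0 °C
Reagents that add atoms: propylmagnesium chloride (CCC[Mg]Cl)
Why: Tamura–Kochi copper-catalysed alkyl–alkyl coupling at the primary bromide of the magnesium alkoxide; the stereocentre is a spectator (S becomes R only through the priority change).

Step 11
Reactants: 14 (R)-2-methylhexan-1-ol
Product: 15 (R)-2-methylhexanal
Conditions: TEMPO (cat.), PhI(OAc)2, CH2Cl2, rt
Reagents that add atoms: none
Why: Oxoammonium oxidation under base-free conditions stops at the aldehyde without epimerizing the α-centre.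

Step 12
Reactants: 15 (R)-2-methylhexanal
Product: 16 (3RS,4R)-2,4-dimethyloct-1-en-3-ol
Conditions: CH2=C(CH3)MgBr, THF, −78 °C
Reagents that add atoms: isopropenylmagnesium bromide (CC(=C)[Mg]Br)
Why: Grignard addition gives the allylic alcohol; the new carbinol centre is lost in the next step, so both epimers are used.

Step 13
Reactants: 16 (3RS,4R)-2,4-dimethyloct-1-en-3-ol
Product: 18 ethyl (4E,6R)-4,6-dimethyldec-4-enoate, via ketene acetal 17 (not isolated)
Conditions: MeC(OEt)3, EtCO2H (cat.), 140 °C, EtOH distilled off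
Reagents that add atoms: triethyl orthoacetate (CCOC(C)(OCC)OCC)
Why: Key step: the Johnson–Claisen [3,3]-sigmatropic rearrangement forms C2–C3 through a chair transition state with the sec-alkyl group pseudo-equatorial, giving the (E)-trisubstituted olefin from both carbinol epimers and leaving C6 untouched.

Step 14
Reactants: 18 ethyl (4E,6R)-4,6-dimethyldec-4-enoate
Product: 21 ethyl (2E,4E,6R)-4,6-dimethyldeca-2,4-dienoate, via selenide 19 (not isolated), via selenoxide 20 (not isolated)
Conditions: LiN(iPr)2, THF, −78 °C; PhSeBr; then H2O2, pyridine, CH2Cl2, 0 °C to rt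
Reagents that add atoms: none
Why: Ester enolate selenenylation and selenoxide syn-elimination give the (2E)-alkene in conjugation with the existing olefin; only the C3 hydrogens are available.

Step 15
Reactants: 21 ethyl (2E,4E,6R)-4,6-dimethyldeca-2,4-dienoate
Product: 22 (2E,4E,6R)-4,6-dimethyldeca-2,4-dienamide
Conditions: AlMe3, NH4Cl, toluene, 0 to 50 °C
Reagents that add atoms: ammonium chloride ([NH4+].[Cl-])
Why: Weinreb aluminium-amide aminolysis converts the conjugated ester into the primary amide by 1,2-attack without touching the diene.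

Step 16
Reactants: 12 (4S,5R)-4-ethenyl-2-iodo-4,5-(isopropylidenedioxy)cyclohex-2-en-1-one; 22 (2E,4E,6R)-4,6-dimethyldeca-2,4-dienamide
Product: 23 (2E,4E,6R)-N-[(3S,4R)-3-ethenyl-3,4-(isopropylidenedioxy)-6-oxocyclohex-1-en-1-yl]-4,6-dimethyldeca-2,4-dienamide
Conditions: CuI (10 mol %), MeNHCH2CH2NHMe (20 mol %), K2CO3, toluene, 60 °C
Reagents that add atoms: none
Why: Goldberg-type copper-catalysed N-vinylation of the primary amide by the activated α-iodoenone forms the C2–N bond; no stereocentre is involved.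

Step 17
Reactants: 23 acetonide-protected enone amide
Product: 24 (2E,4E,6R)-N-[(3S,4R)-3-ethenyl-3,4-dihydroxy-6-oxocyclohex-1-en-1-yl]-4,6-dimethyldeca-2,4-dienamide
Conditions: CF3CO2H/H2O (9:1), CH2Cl2, 0 °C
Reagents that add atoms: none
Why: Acetal hydrolysis frees the cis-diol before the acid-sensitive triene is present; both C–O bonds at the stereocentres are retained.

Step 18
Reactants: 25 glutaconaldehyde potassium salt
Product: 26 (2E,4E)-5-bromopenta-2,4-dienal
Conditions: Ph3PBr2, CH2Cl2, 0 °C to rt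
Reagents that add atoms: triphenylphosphine dibromide (BrP(Br)(c1ccccc1)(c1ccccc1)c1ccccc1)
Why: Becher bromination: the enolate oxygen is activated as an oxyphosphonium and replaced by bromide through addition–elimination, giving the thermodynamic E,E-dienal.

Step 19
Reactants: 26 (2E,4E)-5-bromopenta-2,4-dienal
Product: 27 (2E,4E)-5-bromopenta-2,4-dienoic acid
Conditions: NaClO2, NaH2PO4, 2-methylbut-2-ene, t-BuOH/H2O, 0 °C to rt
Reagents that add atoms: sodium chlorite ([Na+].[O-]Cl=O)
Why: Pinnick oxidation takes the enal to the acid without isomerizing the diene or touching the vinyl bromide.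

Step 20
Reactants: 27 (2E,4E)-5-bromopenta-2,4-dienoic acid; 28 2-amino-3-hydroxycyclopent-2-en-1-one hydrochloride
Product: 30 (2E,4E)-5-bromo-N-(2-hydroxy-5-oxocyclopent-1-en-1-yl)penta-2,4-dienamide, via acid chloride 29 (not isolated)
Conditions: (COCl)2, DMF (cat.), CH2Cl2, 0 °C; then 28, Et3N, THF, 0 °C
Reagents that add atoms: none
Why: Acylation of the amine through the acid chloride gives the amide (any O-acyl isomer transfers the acyl group to nitrogen) with the E,E geometry intact.

Step 21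
Reactants: 24 vinyl carbinol diol amide; 30 (2E,4E)-5-bromo-N-(2-hydroxy-5-oxocyclopent-1-en-1-yl)penta-2,4-dienamide
Product: 31 target, (2E,4E,6R)-N-[(3S,4R)-3,4-dihydroxy-3-[(1E,3E,5E)-7-[(2-hydroxy-5-oxocyclopent-1-en-1-yl)amino]-7-oxohepta-1,3,5-trien-1-yl]-6-oxocyclohex-1-en-1-yl]-4,6-dimethyldeca-2,4-dienamide
Conditions: Pd(OAc)2 (10 mol %), Ag2CO3, DMF, rt to 45 °C, dark
Reagents that add atoms: none
Why: Mizoroki–Heck vinylation under Jeffery-type silver conditions: oxidative addition of the alkenyl bromide to zerovalent palladium with retention, insertion at the terminal CH2 and syn β-hydride elimination give the all-E triene; the tertiary carbinol has no carbinol hydrogen to lose.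

**Compound list**
1 | (−)-quinic acid, (1S,3R,4S,5R)-1,3,4,5-tetrahydroxycyclohexane-1-carboxylic acid | OC(=O)[C@]1(O)C[C@@H](O)[C@@H](O)[C@H](O)C1 | starting material
2 | methyl quinate, methyl (1S,3R,4S,5R)-1,3,4,5-tetrahydroxycyclohexane-1-carboxylate | COC(=O)[C@]1(O)C[C@@H](O)[C@@H](O)[C@H](O)C1 | intermediate
3 | methyl 3,5-bis-O-(tert-butyldimethylsilyl)quinate (quinic acid configuration; 1-OH and 4-OH free) | COC(=O)[C@]1(O)C[C@@H](O[Si](C)(C)C(C)(C)C)[C@@H](O)[C@H](O[Si](C)(C)C(C)(C)C)C1 | intermediate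
4 | methyl (3R,5R)-3,5-bis[(tert-butyldimethylsilyl)oxy]-1-hydroxy-4-oxocyclohexane-1-carboxylate | COC(=O)C1(O)C[C@@H](O[Si](C)(C)C(C)(C)C)C(=O)[C@H](O[Si](C)(C)C(C)(C)C)C1 | intermediate
5 | methyl 3,5-bis-O-(tert-butyldimethylsilyl)-4-C-ethenylquinate; 1-OH, 3-OTBS and the new 4-OH on one face; 5-OTBS, ethenyl and CO2Me on the other | COC(=O)[C@]1(O)C[C@@H](O[Si](C)(C)C(C)(C)C)[C@](O)(C=C)[C@H](O[Si](C)(C)C(C)(C)C)C1 | intermediate
6 | methyl 4-C-ethenylquinate, tetraol with the configuration of 5 | COC(=O)[C@]1(O)C[C@@H](O)[C@](O)(C=C)[C@H](O)C1 | intermediate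
7 | methyl 4-C-ethenyl-3,4-O-isopropylidenequinate (cis-fused acetonide on O3/O4; 1-OH and 5-OH free) | COC(=O)[C@]1(O)C[C@H]2OC(C)(C)O[C@@]2(C=C)[C@H](O)C1 | intermediate
8 | 4-ethenyl-1-(hydroxymethyl)-3,4-O-isopropylidenecyclohexane-1,3,4,5-tetrol (7 with CO2Me reduced to CH2OH) | OC[C@]1(O)C[C@H]2OC(C)(C)O[C@@]2(C=C)[C@H](O)C1 | intermediate
9 | (3R,4S,5R)-4-ethenyl-5-hydroxy-3,4-(isopropylidenedioxy)cyclohexan-1-one | O=C1C[C@H]2OC(C)(C)O[C@@]2(C=C)[C@H](O)C1 | intermediate
10 | 5-O-methanesulfonate of 9 | O=C1C[C@H]2OC(C)(C)O[C@@]2(C=C)[C@H](OS(C)(=O)=O)C1 | intermediate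
11 | (4S,5R)-4-ethenyl-4,5-(isopropylidenedioxy)cyclohex-2-en-1-one | O=C1C[C@H]2OC(C)(C)O[C@@]2(C=C)C=C1 | intermediate
12 | (4S,5R)-4-ethenyl-2-iodo-4,5-(isopropylidenedioxy)cyclohex-2-en-1-one | O=C1C[C@H]2OC(C)(C)O[C@@]2(C=C)C=C1I | intermediate
13 | (S)-3-bromo-2-methylpropan-1-ol | OC[C@H](C)CBr | starting material
14 | (R)-2-methylhexan-1-ol | OC[C@H](C)CCCC | intermediate
15 | (R)-2-methylhexanal | O=C[C@H](C)CCCC | intermediate
16 | (3RS,4R)-2,4-dimethyloct-1-en-3-ol | C=C(C)C(O)[C@H](C)CCCC | intermediate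
17 | (4R)-3-[(1-ethoxyethenyl)oxy]-2,4-dimethyloct-1-ene (mixed ketene acetal) | C=C(C)C(OC(=C)OCC)[C@H](C)CCCC | intermediate
18 | ethyl (4E,6R)-4,6-dimethyldec-4-enoate | CCOC(=O)CC/C(C)=C/[C@H](C)CCCC | intermediate
19 | ethyl (4E,6R)-4,6-dimethyl-2-(phenylselanyl)dec-4-enoate | CCOC(=O)C([Se]c1ccccc1)C/C(C)=C/[C@H](C)CCCC | intermediate
20 | ethyl (4E,6R)-4,6-dimethyl-2-(phenylseleninyl)dec-4-enoate | CCOC(=O)C([Se](=O)c1ccccc1)C/C(C)=C/[C@H](C)CCCC | intermediate
21 | ethyl (2E,4E,6R)-4,6-dimethyldeca-2,4-dienoate | CCOC(=O)/C=C/C(C)=C/[C@H](C)CCCC | intermediate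
22 | (2E,4E,6R)-4,6-dimethyldeca-2,4-dienamide | NC(=O)/C=C/C(C)=C/[C@H](C)CCCC | intermediate
23 | (2E,4E,6R)-N-[(3S,4R)-3-ethenyl-3,4-(isopropylidenedioxy)-6-oxocyclohex-1-en-1-yl]-4,6-dimethyldeca-2,4-dienamide | CCCC[C@@H](C)/C=C(C)/C=C/C(=O)NC1=C[C@]2(C=C)OC(C)(C)O[C@@H]2CC1=O | intermediate
24 | (2E,4E,6R)-N-[(3S,4R)-3-ethenyl-3,4-dihydroxy-6-oxocyclohex-1-en-1-yl]-4,6-dimethyldeca-2,4-dienamide | CCCC[C@@H](C)/C=C(C)/C=C/C(=O)NC1=C[C@@](O)(C=C)[C@H](O)CC1=O | intermediate
25 | glutaconaldehyde potassium salt, potassium (1E,3E)-5-oxopenta-1,3-dien-1-olate | [K+].[O-]/C=C/C=C/C=O | starting material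
26 | (2E,4E)-5-bromopenta-2,4-dienal | O=C/C=C/C=C/Br | intermediate
27 | (2E,4E)-5-bromopenta-2,4-dienoic acid | OC(=O)/C=C/C=C/Br | intermediate
28 | 2-amino-3-hydroxycyclopent-2-en-1-one hydrochloride | NC1=C(O)CCC1=O.Cl | starting material
29 | (2E,4E)-5-bromopenta-2,4-dienoyl chloride | ClC(=O)/C=C/C=C/Br | intermediate
30 | (2E,4E)-5-bromo-N-(2-hydroxy-5-oxocyclopent-1-en-1-yl)penta-2,4-dienamide | O=C(/C=C/C=C/Br)NC1=C(O)CCC1=O | intermediate
31 | (2E,4E,6R)-N-[(3S,4R)-3,4-dihydroxy-3-[(1E,3E,5E)-7-[(2-hydroxy-5-oxocyclopent-1-en-1-yl)amino]-7-oxohepta-1,3,5-trien-1-yl]-6-oxocyclohex-1-en-1-yl]-4,6-dimethyldeca-2,4-dienamide | CCCC[C@@H](C)/C=C(C)/C=C/C(=O)NC1=C[C@@](O)(/C=C/C=C/C=C/C(=O)NC2=C(O)CCC2=O)[C@H](O)CC1=O | target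

**Step count**
Total steps: 21. Longest linear sequence: 12 (steps 1–9, 16, 17, 21, from quinic acid).

**Steps most likely to fail, with fallbacks**

Step 21 (Heck coupling of two unprotected, polyfunctional partners). The risks are β-hydroxide elimination at the tertiary carbinol, polyene isomerization and low conversion. Fallback: set out from 24 and make the bond by Suzuki coupling instead. Cross-metathesis of the terminal vinyl group with vinylboronic acid pinacol ester (second-generation Hoveyda–Grubbs catalyst, CH2Cl2, 40 °C) gives (2E,4E,6R)-N-[(3S,4R)-3,4-dihydroxy-6-oxo-3-[(E)-2-(4,4,5,5-tetramethyl-1,3,2-dioxaborolan-2-yl)ethenyl]cyclohex-1-en-1-yl]-4,6-dimethyldeca-2,4-dienamide F8. Suzuki–Miyaura coupling of this boronate with 30 (Pd(dppf)Cl2, K3PO4, THF/H2O, rt) comes back to the route at 31.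

Step 16 (copper-catalysed amidation of a base-sensitive α-iodoenone with a weakly nucleophilic dienamide). Fallback: bring in nitrogen as azide without a halide, setting out from 11 and 21.
- Nucleophilic epoxidation of 11 (H2O2, NaOH, MeOH, 0 °C) gives the 2,3-epoxide of 11 F2.
- NaN3 and NH4Cl (MeOH/H2O, 60 °C) open it at C2 to the 2-azido-3-hydroxy ketone F3, which loses water to (4S,5R)-2-azido-4-ethenyl-4,5-(isopropylidenedioxy)cyclohex-2-en-1-one F4.
- Staudinger reduction (PPh3, THF/H2O) gives (4S,5R)-2-amino-4-ethenyl-4,5-(isopropylidenedioxy)cyclohex-2-en-1-one F5.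
- Separately, 21 is saponified (LiOH, THF/H2O) to (2E,4E,6R)-4,6-dimethyldeca-2,4-dienoic acid F6 and turned ((COCl)2, DMF cat., CH2Cl2) into (2E,4E,6R)-4,6-dimethyldeca-2,4-dienoyl chloride F7.
- Acylation of the amino enone with this chloride (pyridine, DMAP, CH2Cl2) comes back to the route at 23.

Step 4 (vinyl Grignard addition to a ketone flanked by two silyloxy groups, with a methyl ester present). The risks are enolization, ester attack and sluggish addition. Fallback: set out from 4 and use the slimmer, less basic cerium acetylide (HC≡CMgBr premixed with CeCl3, THF, −78 °C). This gives methyl (3R,5R)-3,5-bis[(tert-butyldimethylsilyl)oxy]-4-ethynyl-1,4-dihydroxycyclohexane-1-carboxylate F1. Semi-hydrogenation (H2, Pd/CaCO3 poisoned with Pb(OAc)2, quinoline, EtOAc) comes back to the route at 5.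

**Further compounds**
F1 | step 4 | methyl (3R,5R)-3,5-bis[(tert-butyldimethylsilyl)oxy]-4-ethynyl-1,4-dihydroxycyclohexane-1-carboxylate (4-OH on the face of 1-OH) | COC(=O)[C@]1(O)C[C@@H](O[Si](C)(C)C(C)(C)C)[C@](O)(C#C)[C@H](O[Si](C)(C)C(C)(C)C)C1
F2 | step 16 | 2,3-epoxide of 11 (epoxide face not defined) | O=C1C[C@H]2OC(C)(C)O[C@@]2(C=C)C3OC13
F3 | step 16 | 2-azido-3-hydroxy ketone from azide opening of F2 (C2 and C3 not defined) | O=C1C[C@H]2OC(C)(C)O[C@@]2(C=C)C(O)C1N=[N+]=[N-]
F4 | step 16 | (4S,5R)-2-azido-4-ethenyl-4,5-(isopropylidenedioxy)cyclohex-2-en-1-one | O=C1C[C@H]2OC(C)(C)O[C@@]2(C=C)C=C1N=[N+]=[N-]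
F5 | step 16 | (4S,5R)-2-amino-4-ethenyl-4,5-(isopropylidenedioxy)cyclohex-2-en-1-one | O=C1C[C@H]2OC(C)(C)O[C@@]2(C=C)C=C1N
F6 | step 16 | (2E,4E,6R)-4,6-dimethyldeca-2,4-dienoic acid | OC(=O)/C=C/C(C)=C/[C@H](C)CCCC
F7 | step 16 | (2E,4E,6R)-4,6-dimethyldeca-2,4-dienoyl chloride | ClC(=O)/C=C/C(C)=C/[C@H](C)CCCC
F8 | step 21 | (2E,4E,6R)-N-[(3S,4R)-3,4-dihydroxy-6-oxo-3-[(E)-2-(4,4,5,5-tetramethyl-1,3,2-dioxaborolan-2-yl)ethenyl]cyclohex-1-en-1-yl]-4,6-dimethyldeca-2,4-dienamide | CCCC[C@@H](C)/C=C(C)/C=C/C(=O)NC1=C[C@@](O)(/C=C/B2OC(C)(C)C(C)(C)O2)[C@H](O)CC1=O
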